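The cyclohexenone ring is numbered C1 (ketone), C2 (CH2OH), C3, C4 (angelate), C5 (isopropyl), C6 (epoxyangelate). Everything rests on cutting C5–C6, the bond that also closes the p-menthane ring in biosynthesis. The feature exploited is the C6 carbinol flanked by the C1 ketone and by the isopropyl-bearing C5: read as isopropenyl, this is a carbonyl-ene retron. The key step, a chelation-activated intramolecular glyoxal-ene reaction, closes the ring, sets C5 and C6 and frees only the C6 hydroxyl in one operation. Its precursor is an acyclic oxidised neral analogue: a (Z)-2-oxo-enal bearing a silyloxy stereocentre and a prenyl-type alkene. C4 is inverted later, as the angelate enters.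

Key step: step 10

Assumption: in step 4 the (S,S)-ligand is taken to deliver the (R)-carbinol (attack on the Si face of the aldehyde); if the sense proves opposite, the equally available (R,R)-ligand is used.

Step 1
Reactants: 1 angelic acid
Product: 2 (Z)-2-methylbut-2-en-1-ol
Conditions: LiAlH4, Et2O, 0 °C to rt
Reagents that add atoms: none
Why: Hydride reduction of the conjugated carboxylic acid should proceed in the 1,2-sense to the allylic alcohol and leave the (Z)-trisubstituted alkene untouched.

Step 2
Reactants: 2 (Z)-2-methylbut-2-en-1-ol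
Product: 3 [(2S,3R)-2,3-dimethyloxiran-2-yl]methanol
Conditions: Ti(OiPr)4 (cat.), L-(+)-diethyl tartrate (cat.), t-BuOOH, 4 Å MS, CH2Cl2, −20 °C
Reagents that add atoms: tert-butyl hydroperoxide, CC(C)(C)OO
Why: Sharpless asymmetric epoxidation with the L-(+)-tartrate should give the (2S,3R)-epoxy alcohol, as it does for (Z)-allylic alcohols in general; the syn oxygen transfer keeps the C3 methyl cis to CH2OH and so sets both epoxide stereocentres.

Step 3
Reactants: 3 [(2S,3R)-2,3-dimethyloxiran-2-yl]methanol
Product: 4 (2R,3R)-2,3-dimethyloxirane-2-carboxylic acid (epoxyangelic acid)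
Conditions: RuCl3·xH2O (cat.), NaIO4, MeCN/EtOAc/H2O, 0 °C to rt
Reagents that add atoms: water, O
Why: Catalytic RuO4 oxidation takes the primary alcohol through the aldehyde hydrate to the acid without touching the epoxide; the C2 descriptor changes from S to R only because the substituent priorities change.

Step 4
Reactants: 5 3-methylbut-2-enal, 6 4-methoxybenzyl propargyl ether
Product: 8 (R)-1-[(4-methoxybenzyl)oxy]-6-methylhept-5-en-2-yn-4-ol, via alkynyl(methyl)zinc 7 (not isolated)
Conditions: Me2Zn, (S,S)-ProPhenol [2,6-bis{[(S)-2-(hydroxydiphenylmethyl)pyrrolidin-1-yl]methyl}-4-methylphenol] (cat.), Ph3PO (cat.), toluene, 0 °C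
Reagents that add atoms: none
Why: The dinuclear zinc–ProPhenol asymmetric alkynylation, a method suited to α,β-unsaturated aldehydes, should add 7 to one aldehyde face and set the carbinol centre (future C4) as R.

Step 5
Reactants: 8 (R)-1-[(4-methoxybenzyl)oxy]-6-methylhept-5-en-2-yn-4-ol
Product: 10 (2Z,4R)-2-iodo-1-[(4-methoxybenzyl)oxy]-6-methylhepta-2,5-dien-4-ol, via cyclic vinylalanate 9 (not isolated)
Conditions: NaAlH2(OCH2CH2OMe)2 (Red-Al), THF, 0 °C to rt; then NIS, −78 to 0 °C
Reagents that add atoms: N-iodosuccinimide, O=C1CCC(=O)N1I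
Why: Alkoxide-directed trans-hydroalumination places aluminium on the alkyne carbon remote from the carbinol inside the five-membered alanate 9, and iodinolysis with retention gives the (Z)-iodoalkene with iodine (the future C1 site) cis to the carbinol carbon.

Step 6
Reactants: 10 (2Z,4R)-2-iodo-1-[(4-methoxybenzyl)oxy]-6-methylhepta-2,5-dien-4-ol
Product: 11 tert-butyl{[(2Z,4R)-2-iodo-1-(4-methoxybenzyloxy)-6-methylhepta-2,5-dien-4-yl]oxy}dimethylsilane
Conditions: TBSCl, imidazole, DMF, rt
Reagents that add atoms: tert-butyldimethylsilyl chloride, CC(C)(C)[Si](C)(C)Cl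
Why: This standard silylation blocks hemiketal and furan formation once the cis ketone is in place, and the silyl ether later serves as the steering group of the key step.

Step 7
Reactants: 11 silyl ether of the iodo dienol, 12 (tert-butyldimethylsilyloxy)acetaldehyde
Product: 13 (3Z,5R)-1,5-bis(tert-butyldimethylsilyloxy)-3-{[(4-methoxybenzyl)oxy]methyl}-7-methylocta-3,6-dien-2-ol (C2 epimers)
Conditions: CrCl2, NiCl2 (cat.), DMF, rt
Reagents that add atoms: none
Why: In the Nozaki–Hiyama–Kishi coupling the alkenylchromium species keeps the trisubstituted alkene geometry and adds to the aldehyde under non-basic conditions, which avoids the 1,4 oxygen-to-carbon silyl shift expected of the alkenyllithium; the new carbinol centre is lost in step 9.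

Step 8
Reactants: 13 bis-silyl ether
Product: 14 (3Z,5R)-5-(tert-butyldimethylsilyloxy)-3-{[(4-methoxybenzyl)oxy]methyl}-7-methylocta-3,6-diene-1,2-diol (C2 epimers)
Conditions: HF·pyridine, pyridine, THF, 0 °C
Reagents that add atoms: none
Why: In this chemoselective desilylation, buffered fluoride should cleave the unhindered primary silyl ether much faster than the hindered secondary one.

Step 9
Reactants: 14 diol
Product: 15 (3Z,5R)-5-(tert-butyldimethylsilyloxy)-3-{[(4-methoxybenzyl)oxy]methyl}-7-methyl-2-oxoocta-3,6-dienal
Conditions: (COCl)2, DMSO, CH2Cl2, −78 °C; Et3N, −78 to −30 °C; dried and used at once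
Reagents that add atoms: none
Why: Swern oxidation turns both hydroxyls of a 1,2-diol into carbonyl groups without glycol cleavage, and the low temperature should preserve the (Z)-alkene and the silyl ether.

Step 10
Reactants: 15 (Z)-2-oxo-enal
Product: 16 (4S,5S,6S)-4-(tert-butyldimethylsilyloxy)-6-hydroxy-2-{[(4-methoxybenzyl)oxy]methyl}-5-(prop-1-en-2-yl)cyclohex-2-en-1-one (all-trans at C4, C5, C6)
Conditions: Cu(OTf)2 (cat.), 2,2'-(propane-2,2-diyl)bis(4,4-dimethyl-4,5-dihydrooxazole) (cat.), 4 Å MS, CH2Cl2, −20 °C to rt
Reagents that add atoms: none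
Why: Divalent copper binds both oxygens of the s-cis 1,2-dicarbonyl unit of 15, and C5 of the trisubstituted alkene attacks the activated aldehyde carbon C6 while an allylic methyl hydrogen passes to the aldehyde oxygen through a six-centre, asynchronous concerted carbonyl-ene transition state. The closest known reaction types are the cyclisation of citronellal to isopulegol or of neral to isopiperitenol and the Cu(OTf)2–bis(oxazoline)-catalysed intramolecular ene reactions of unsaturated 1,2-dicarbonyl compounds. The cyclohexenone ring closes in a 6-exo-trig mode at both the alkene and the carbonyl group, made easy by the (Z)-alkene that already holds C1 and C4 on one side. C6 is controlled by the chelate, which keeps the aldehyde oxygen coplanar with the C1 carbonyl so that the new hydroxyl is equatorial, and C5 by the chair-like ene geometry, which needs the isopropenyl carbon gauche to that oxygen, hence equatorial and trans. The absolute sense of both comes from C4, because allylic 1,3-strain with the cis methyl of the isopropylidene group puts H4 in the alkene plane and the silyloxy group pseudo-equatorial, trans to the new isopropenyl group. The step needs reaction at the aldehyde and not at the conjugated ketone (which would give a five-membered ring) and no ionisation of the doubly allylic silyl ether, secured by the higher electrophilicity of the aldehyde and by a mild aprotic catalyst with molecular sieves.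

Step 11
Reactants: 16 ene product, 4 (2R,3R)-epoxyangelic acid
Product: 17 (4S,5S,6S)-4-(tert-butyldimethylsilyloxy)-6-[(2R,3R)-2,3-dimethyloxirane-2-carbonyloxy]-2-{[(4-methoxybenzyl)oxy]methyl}-5-(prop-1-en-2-yl)cyclohex-2-en-1-one
Conditions: 2-methyl-6-nitrobenzoic anhydride, DMAP (cat.), Et3N, CH2Cl2, rt
Reagents that add atoms: none
Why: The Shiina esterification (mixed anhydride activated by DMAP) should acylate the equatorial C6 hydroxyl with the α-quaternary acid under mild conditions and cap the isomerisation-prone α'-hydroxy enone with retention at every centre.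

Step 12
Reactants: 17 isopropenyl ester
Product: 18 (4S,5S,6S)-4-(tert-butyldimethylsilyloxy)-6-[(2R,3R)-2,3-dimethyloxirane-2-carbonyloxy]-5-isopropyl-2-{[(4-methoxybenzyl)oxy]methyl}cyclohex-2-en-1-one
Conditions: H2 (1 atm), RhCl(PPh3)3 (cat.), toluene/EtOH, rt
Reagents that add atoms: none
Why: Homogeneous hydrogenation with RhCl(PPh3)3 reduces a 1,1-disubstituted alkene much faster than a trisubstituted conjugated one, as in the reduction of carvone to carvotanacetone, and spares benzyl-type ethers and epoxides.

Step 13
Reactants: 18 silyl ether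
Product: 19 (4S,5R,6S)-6-[(2R,3R)-2,3-dimethyloxirane-2-carbonyloxy]-4-hydroxy-5-isopropyl-2-{[(4-methoxybenzyl)oxy]methyl}cyclohex-2-en-1-one
Conditions: HF·pyridine, THF, 0 °C to rt
Reagents that add atoms: none
Why: Fluoride desilylation in a non-basic medium should free the C4 hydroxyl without acyl migration, elimination or opening of the electron-poor epoxide; the C5 descriptor changes only through priorities.

Step 14
Reactants: 19 C4 alcohol, 1 angelic acid
Product: 20 (4R,5R,6S)-4-[(Z)-2-methylbut-2-enoyloxy]-6-[(2R,3R)-2,3-dimethyloxirane-2-carbonyloxy]-5-isopropyl-2-{[(4-methoxybenzyl)oxy]methyl}cyclohex-2-en-1-one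
Conditions: PPh3, DIAD, toluene, 0 °C to rt
Reagents that add atoms: none
Why: In this Mitsunobu esterification the pseudo-equatorial C4 oxyphosphonium group has no antiperiplanar hydrogen at C5, so angelate should displace it by SN2 with inversion (the menthol to neomenthyl ester case) to give the ester cis to isopropyl, and the neutral medium keeps the (Z)-angelate geometry.

Step 15
Reactants: 20 4-methoxybenzyl ether
Product: 21 target, (4R,5R,6S)-4-angeloyloxy-6-[(2R,3R)-epoxyangeloyloxy]-2-(hydroxymethyl)-5-isopropylcyclohex-2-en-1-one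
Conditions: DDQ, CH2Cl2/pH 7 buffer, 0 °C
Reagents that add atoms: none
Why: Oxidative cleavage of the electron-rich benzyl ether by DDQ, followed by hydrolysis of the oxocarbenium ion, releases the primary alcohol under neutral conditions that both esters, the epoxide and the enone tolerate.

Compound list
1 | angelic acid, (Z)-2-methylbut-2-enoic acid | C/C=C(/C)C(=O)O | starting material
2 | (Z)-2-methylbut-2-en-1-ol | C/C=C(/C)CO | intermediate
3 | [(2S,3R)-2,3-dimethyloxiran-2-yl]methanol | OC[C@]1(C)O[C@@H]1C | intermediate
4 | (2R,3R)-2,3-dimethyloxirane-2-carboxylic acid | OC(=O)[C@]1(C)O[C@@H]1C | intermediate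
5 | 3-methylbut-2-enal | CC(C)=CC=O | starting material
6 | 4-methoxybenzyl propargyl ether | C#CCOCc1ccc(OC)cc1 | starting material
7 | methyl{3-[(4-methoxybenzyl)oxy]prop-1-ynyl}zinc (not isolated) | C[Zn]C#CCOCc1ccc(OC)cc1 | intermediate
8 | (R)-1-[(4-methoxybenzyl)oxy]-6-methylhept-5-en-2-yn-4-ol | O[C@H](C=C(C)C)C#CCOCc1ccc(OC)cc1 | intermediate
9 | sodium salt of the five-membered cyclic alkoxy(vinyl)alanate (not isolated) | [Na+].COCCO[Al-]1(OCCOC)O[C@H](C=C(C)C)C=C1COCc1ccc(OC)cc1 | intermediate
10 | (2Z,4R)-2-iodo-1-[(4-methoxybenzyl)oxy]-6-methylhepta-2,5-dien-4-ol | O[C@H](C=C(C)C)/C=C(\I)COCc1ccc(OC)cc1 | intermediate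
11 | tert-butyldimethylsilyl ether of 10 | CC(C)(C)[Si](C)(C)O[C@H](C=C(C)C)/C=C(\I)COCc1ccc(OC)cc1 | intermediate
12 | (tert-butyldimethylsilyloxy)acetaldehyde | CC(C)(C)[Si](C)(C)OCC=O | starting material
13 | (3Z,5R)-1,5-bis(tert-butyldimethylsilyloxy)-3-{[(4-methoxybenzyl)oxy]methyl}-7-methylocta-3,6-dien-2-ol, C2 epimers | CC(C)(C)[Si](C)(C)O[C@H](C=C(C)C)/C=C(\C(O)CO[Si](C)(C)C(C)(C)C)COCc1ccc(OC)cc1 | intermediate
14 | (3Z,5R)-5-(tert-butyldimethylsilyloxy)-3-{[(4-methoxybenzyl)oxy]methyl}-7-methylocta-3,6-diene-1,2-diol, C2 epimers | CC(C)(C)[Si](C)(C)O[C@H](C=C(C)C)/C=C(\C(O)CO)COCc1ccc(OC)cc1 | intermediate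
15 | (3Z,5R)-5-(tert-butyldimethylsilyloxy)-3-{[(4-methoxybenzyl)oxy]methyl}-7-methyl-2-oxoocta-3,6-dienal | CC(C)(C)[Si](C)(C)O[C@H](C=C(C)C)/C=C(\C(=O)C=O)COCc1ccc(OC)cc1 | intermediate
16 | (4S,5S,6S)-4-(tert-butyldimethylsilyloxy)-6-hydroxy-2-{[(4-methoxybenzyl)oxy]methyl}-5-(prop-1-en-2-yl)cyclohex-2-en-1-one | CC(C)(C)[Si](C)(C)O[C@H]1C=C(COCc2ccc(OC)cc2)C(=O)[C@@H](O)[C@@H]1C(C)=C | intermediate
17 | C6 (2R,3R)-epoxyangelate of 16 | CC(C)(C)[Si](C)(C)O[C@H]1C=C(COCc2ccc(OC)cc2)C(=O)[C@@H](OC(=O)[C@]2(C)O[C@@H]2C)[C@@H]1C(C)=C | intermediate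
18 | 5-isopropyl analogue of 17, (4S,5S,6S) | CC(C)(C)[Si](C)(C)O[C@H]1C=C(COCc2ccc(OC)cc2)C(=O)[C@@H](OC(=O)[C@]2(C)O[C@@H]2C)[C@@H]1C(C)C | intermediate
19 | (4S,5R,6S)-4-hydroxy compound from 18 | O[C@H]1C=C(COCc2ccc(OC)cc2)C(=O)[C@@H](OC(=O)[C@]2(C)O[C@@H]2C)[C@@H]1C(C)C | intermediate
20 | (4R,5R,6S)-4-angelate, 4-methoxybenzyl ether of the target | C/C=C(/C)C(=O)O[C@@H]1C=C(COCc2ccc(OC)cc2)C(=O)[C@@H](OC(=O)[C@]2(C)O[C@@H]2C)[C@@H]1C(C)C | intermediate
21 | CNP0293054.1, (4R,5R,6S)-4-angeloyloxy-6-[(2R,3R)-epoxyangeloyloxy]-2-(hydroxymethyl)-5-isopropylcyclohex-2-en-1-one | C/C=C(/C)C(=O)O[C@@H]1C=C(CO)C(=O)[C@@H](OC(=O)[C@]2(C)O[C@@H]2C)[C@@H]1C(C)C | target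

Total step count: 15. Longest linear sequence: 12 steps (steps 4 to 15, from 5 and 6).

Steps most likely to fail

Step 10. Three processes could stall ring closure. The Lewis acid may ionise the doubly allylic silyl ether, reversible conjugate addition may isomerise the (Z)-enone, or the glyoxal may rest as hydrate or oligomer. The fallback avoids the 2-oxo aldehyde and sets out from diol 14. Its primary hydroxyl is oxidised selectively (TEMPO, PhI(OAc)2, CH2Cl2) to the 2-hydroxy aldehyde F1. Me2AlCl (two equivalents, CH2Cl2, −78 °C) then turns the free hydroxyl into an aluminium alkoxide that chelates the aldehyde, scavenges protons and promotes the same carbonyl-ene closure to the cyclohexene-1,6-diol F2. MnO2 finally oxidises only the allylic C1 carbinol, and the route is rejoined at 16.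

Step 14. Substitution next to the isopropyl group may be slow. Loss of the activated oxygen by elimination with subsequent aromatisation, or consumption of the weakly acidic angelic acid as its anhydride, could then take over. The fallback separates the inversion from the introduction of the angelate and sets out from 19. A Mitsunobu reaction with the more acidic 4-nitrobenzoic acid, the remedy known for menthol-type alcohols, gives the inverted 4-nitrobenzoate F3. Selective methanolysis of this activated ester (NaN3, MeOH), which the hindered α-quaternary epoxy ester should survive, gives the (4R)-alcohol F4. Acylation with retention by the mixed anhydride of angelic acid and 2,4,6-trichlorobenzoyl chloride (Et3N, toluene, warm) returns to the route at 20.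

Step 4. Facial discrimination on the β,β-disubstituted enal may be poor, or methyl transfer and self-condensation of the enal may compete. The fallback separates carbon–carbon bond formation from stereocontrol and sets out from 6. Acylative Sonogashira coupling with 3-methylbut-2-enoyl chloride (PdCl2(PPh3)2, CuI, Et3N) gives the ynone F5. Midland reduction with (R)-B-isopinocampheyl-9-borabicyclo[3.3.1]nonane, which treats the alkynyl group as the small substituent as in the reduction of 1-octyn-3-one to the (R)-alcohol, returns to the route at 8.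

Further compounds
F1 | step 10 | (3Z,5R)-5-(tert-butyldimethylsilyloxy)-2-hydroxy-3-{[(4-methoxybenzyl)oxy]methyl}-7-methylocta-3,6-dienal, C2 epimers | CC(C)(C)[Si](C)(C)O[C@H](C=C(C)C)/C=C(\C(O)C=O)COCc1ccc(OC)cc1
F2 | step 10 | C1 carbinol analogue of 16 (cyclohex-2-ene-1,6-diol, C1 epimers, C4 to C6 as in 16) | CC(C)(C)[Si](C)(C)O[C@H]1C=C(COCc2ccc(OC)cc2)C(O)[C@@H](O)[C@@H]1C(C)=C
F3 | step 14 | (4R)-4-nitrobenzoate derived from 19 with inversion | O=C(O[C@@H]1C=C(COCc2ccc(OC)cc2)C(=O)[C@@H](OC(=O)[C@]2(C)O[C@@H]2C)[C@@H]1C(C)C)c1ccc(cc1)[N+](=O)[O-]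
F4 | step 14 | (4R)-epimer of alcohol 19 | O[C@@H]1C=C(COCc2ccc(OC)cc2)C(=O)[C@@H](OC(=O)[C@]2(C)O[C@@H]2C)[C@@H]1C(C)C
F5 | step 4 | 1-[(4-methoxybenzyl)oxy]-6-methylhept-5-en-2-yn-4-one | CC(C)=CC(=O)C#CCOCc1ccc(OC)cc1
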